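**Strategy.** Atoms are numbered as in a labdane: the ring is C1–C5 plus C10, with C4 the gem-dimethyl carbon, C5 the CH bearing the oxobutyl arm and C10 the quaternary carbon bearing CH3 and acyl carbon C9. Everything rests on the crowded C4–C5 ring bond between these centres: it is made by a semipinacol ring expansion in which C5 shifts from carbinol carbon C3 to an isopropenyl-derived C4, which in one operation builds the cyclohexane, the gem-dimethyl group and a disposable C3 ketone while carrying the C5/C10 configuration through unchanged. The precursor is a 1-isopropenylcyclopentanol with the ketal-protected arm on the adjacent carbon, trans to a silylmethyl group (masked C9) on the neighbouring methyl-bearing quaternary carbon.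

Key step: step 5

Remark 1: the side chain is C9(=O)–C11H2–C12H2–C13(CH3)=C14H–C15H2OAc. C9 travels as the silylmethyl carbon, so only C11–C15 and the C13 methyl are added late: C11 from MeMgBr and C12–C15 from prenyl acetate. A C6 aldehyde from cleavage of a geranyl ester would bring one carbon too many for coupling to a C9 aldehyde.

Remark 2: the arm is attached by Michael addition to methyl vinyl ketone and ketalised afterwards, because alkylation of an enolate next to a quaternary carbon with an unactivated β-ketal iodide is unreliable.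

Remark 3: the C4 cation is generated by hydrogen-atom transfer under neutral conditions, because a tertiary allylic alcohol tends to ionise and dehydrate under strong Brønsted or Lewis acid, which would also endanger the dioxolane. The carbinol configuration of 10 is left open, since both epimers give 11.

**Route**

Step 1
Reactants: 1 (chloromethyl)dimethyl(phenyl)silane; 2 3-methylcyclopent-2-en-1-one
Product: 5 (R)-3-[(dimethylphenylsilyl)methyl]-3-methyl-1-(trimethylsilyloxy)cyclopent-1-ene, via silylmethyl Grignard reagent 3 (not isolated), via magnesium enolate 4 (not isolated)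
Conditions: 1, Mg, Et2O, reflux; then 2, Cu(OTf)2 (3 mol %), chiral imidazolinium salt (NHC precursor, 4 mol %), Et2O, −30 to 0 °C; then TMSCl, Et3N, DMPU, 0 °C to rt
Reagents that add atoms: chlorotrimethylsilane, C[Si](C)(C)Cl
Why: Copper–NHC-catalysed asymmetric conjugate addition of a Grignard reagent to a β-methyl cyclic enone, a known route to quaternary centres, should set C10 as (R) by ligand-controlled face selection (ligand enantiomer chosen accordingly), and O-silylation of the magnesium enolate fixes the enol double bond on the side of the new quaternary carbon.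

Step 2
Reactants: 5 enol silane; 6 methyl vinyl ketone (but-3-en-2-one)
Product: 7 (2S,3R)-3-[(dimethylphenylsilyl)methyl]-3-methyl-2-(3-oxobutyl)cyclopentan-1-one
Conditions: BF3·OEt2 (20 mol %), i-PrOH, CH2Cl2, −78 °C
Reagents that add atoms: none
Why: Mukaiyama–Michael addition of the regiodefined enol silane installs the whole oxobutyl arm next to the quaternary carbon without a free enolate that could equilibrate, and the enone should approach the face opposite the larger CH2SiMe2Ph group, so that the arm at the new centre (C5) is trans to it, which is also the more stable arrangement at this epimerisable position.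

Step 3
Reactants: 7 diketone
Product: 8 (2S,3R)-3-[(dimethylphenylsilyl)methyl]-3-methyl-2-[2-(2-methyl-1,3-dioxolan-2-yl)ethyl]cyclopentan-1-one
Conditions: (TMSOCH2)2, TMSOTf (cat.), CH2Cl2, −78 °C; pyridine quench
Reagents that add atoms: 1,2-bis(trimethylsilyloxy)ethane, C[Si](C)(C)OCCO[Si](C)(C)C
Why: Kinetically controlled silyl-ketalisation should select the unhindered methyl ketone over the ring ketone, which is flanked by a tertiary carbon next to a quaternary one; any minor C2 epimer can be separated or equilibrated (NaOMe, MeOH) at this stage.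

Step 4
Reactants: 8 keto ketal; 9 isopropenylmagnesium bromide
Product: 10 (2S,3R)-3-[(dimethylphenylsilyl)methyl]-3-methyl-2-[2-(2-methyl-1,3-dioxolan-2-yl)ethyl]-1-(prop-1-en-2-yl)cyclopentan-1-ol (either or both C1 epimers)
Conditions: LaCl3·2LiCl, THF, 0 °C
Reagents that add atoms: none
Why: Lanthanide-promoted Grignard 1,2-addition suppresses enolisation of the hindered α-branched ketone; the new carbinol centre (attack expected anti to the adjacent arm) needs no control because it becomes the carbonyl carbon in step 5.

Step 5
Reactants: 10 isopropenylcyclopentanol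
Product: 11 (3R,4R)-4-[(dimethylphenylsilyl)methyl]-2,2,4-trimethyl-3-[2-(2-methyl-1,3-dioxolan-2-yl)ethyl]cyclohexan-1-one
Conditions: N,N'-bis(3,5-di-tert-butylsalicylidene)ethylenediaminocobalt (C32H46CoN2O2, 5 mol %), N-fluoro-2,4,6-trimethylpyridinium triflate, PhSiH3, acetone, 0 °C to rt
Reagents that add atoms: none
Why: A trivalent cobalt hydride, formed from the divalent cobalt salen complex, the N-fluoropyridinium oxidant and PhSiH3, transfers a hydrogen atom to the CH2 terminus of the isopropenyl group; the tertiary C4 radical is trapped by cobalt and oxidised to a tetravalent alkylcobalt, a C4 cation equivalent, from which the C3–C5 bond shifts to C4 while the hydroxyl becomes the C3 carbonyl and collidine takes up the proton. The closest known reaction type is the hydrogen-atom-transfer-initiated radical–polar crossover semipinacol rearrangement of tertiary allylic alcohols, the non-acidic counterpart of the protio-semipinacol ring expansion of 1-alkenylcycloalkanols. The six-membered ring is closed by ring expansion through a 1,2-alkyl shift, not by cyclisation, so no exo or endo closure is involved. No stereocentre is created: C4 becomes CMe2, C5 migrates with retention, C10 is untouched and the carbinol centre is lost, so both epimers of 10 converge on 11. The step needs migration of C5 and not of the ring CH2 (C2), which the higher migratory aptitude of the more substituted carbon should secure, and it needs closure of the hydroxyl onto C4 to an epoxide to stay slower than the shift. Generating the cation at C4 from the alkene under neutral conditions avoids ionisation of the tertiary allylic C3–O bond and should leave the dioxolane and the Si–Ph bond intact.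

Step 6
Reactants: 11 ring-expanded ketone
Product: 13 dimethyl(phenyl){[(1R,2R)-1,3,3-trimethyl-2-[2-(2-methyl-1,3-dioxolan-2-yl)ethyl]cyclohexyl]methyl}silane, via hydrazone 12 (not isolated)
Conditions: N2H4·H2O, KOH, diethylene glycol, 130 °C then 200 °C
Reagents that add atoms: none
Why: Wolff–Kishner reduction (Huang–Minlon procedure) is the standard way to delete a ketone flanked by a gem-dimethyl carbon, as in ring A of 3-oxo-4,4-dimethyl terpenoids, and the dioxolane and the alkyl C–Si bond tolerate hot alkali; no stereocentre is α to the carbonyl.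

Step 7
Reactants: 13 silane
Product: 14 {(1R,2R)-1,3,3-trimethyl-2-[2-(2-methyl-1,3-dioxolan-2-yl)ethyl]cyclohexyl}methanol
Conditions: t-BuOOH, KH, n-Bu4NF, NMP, 70 °C
Reagents that add atoms: tert-butyl hydroperoxide, CC(C)(C)OO
Why: Fleming–Tamao oxidation in its basic variant (peroxide anion attacks silicon, then the aryl and the alkyl group shift from Si to O) converts the neopentyl C–Si bond into C9–OH without acid, so the dioxolane survives and no stereocentre is touched.

Step 8
Reactants: 14 primary alcohol
Product: 15 (1R,2R)-1,3,3-trimethyl-2-[2-(2-methyl-1,3-dioxolan-2-yl)ethyl]cyclohexane-1-carbaldehyde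
Conditions: n-Pr4N[RuO4] (5 mol %), NMO, 4 Å MS, CH2Cl2, rt
Reagents that add atoms: none
Why: Ley–Griffith oxidation is neutral and stops at the aldehyde, which cannot enolise or epimerise because its α-carbon (C10) is quaternary.

Step 9
Reactants: 15 aldehyde
Product: 16 1-{(1R,2R)-1,3,3-trimethyl-2-[2-(2-methyl-1,3-dioxolan-2-yl)ethyl]cyclohexyl}ethan-1-ol (both carbinol epimers)
Conditions: MeMgBr, THF, 0 °C
Reagents that add atoms: methylmagnesium bromide, C[Mg]Br
Why: Grignard addition to a non-enolisable aldehyde supplies C11; the new carbinol centre is uncontrolled and immaterial because it is oxidised in the next step.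

Step 10
Reactants: 16 secondary alcohol
Product: 17 1-{(1R,2R)-1,3,3-trimethyl-2-[2-(2-methyl-1,3-dioxolan-2-yl)ethyl]cyclohexyl}ethan-1-one
Conditions: n-Pr4N[RuO4] (5 mol %), NMO, 4 Å MS, CH2Cl2, rt
Reagents that add atoms: none
Why: Ley–Griffith oxidation of the secondary alcohol gives the C9 methyl ketone under neutral conditions that leave the dioxolane intact.

Step 11
Reactants: 18 prenyl acetate (3-methylbut-2-en-1-yl acetate)
Product: 19 (E)-4-hydroxy-3-methylbut-2-en-1-yl acetate
Conditions: SeO2 (cat.), t-BuOOH, CH2Cl2, rt
Reagents that add atoms: selenium dioxide, O=[Se]=O; tert-butyl hydroperoxide, CC(C)(C)OO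
Why: Riley allylic oxidation (ene reaction, then [2,3]-sigmatropic shift) hydroxylates the methyl group trans to the chain, which fixes the E geometry of the future C13=C14 bond.

Step 12
Reactants: 19 allylic alcohol
Product: 20 (E)-4-bromo-3-methylbut-2-en-1-yl acetate
Conditions: CBr4, PPh3, CH2Cl2, 0 °C
Reagents that add atoms: tetrabromomethane, BrC(Br)(Br)Br
Why: Appel bromination proceeds by SN2 displacement at the primary allylic carbon at low temperature, without allylic shift or loss of olefin geometry, and leaves the acetate alone.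

Step 13
Reactants: 17 methyl ketone; 20 allylic bromide
Product: 22 (2E)-3-methyl-6-oxo-6-{(1R,2R)-1,3,3-trimethyl-2-[2-(2-methyl-1,3-dioxolan-2-yl)ethyl]cyclohexyl}hex-2-en-1-yl acetate, via lithium enolate 21 (not isolated)
Conditions: LiN(i-Pr)2, THF, −78 °C; then 20, DMPU, −78 to −30 °C
Reagents that add atoms: none
Why: The ketone can enolise only toward its methyl group because C10 is quaternary, and SN2 alkylation of this lithium enolate by the reactive allylic bromide forms C11–C12 with the E olefin and the acetate already in place.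

Step 14
Reactants: 22 ketal acetate
Product: 23 (2E)-3-methyl-6-oxo-6-[(1R,2R)-1,3,3-trimethyl-2-(3-oxobutyl)cyclohexyl]hex-2-en-1-yl acetate (CNP0326957.1)
Conditions: 1 M HCl, THF, rt
Reagents that add atoms: water, O
Why: Mild acid hydrolysis of the dioxolane frees the methyl ketone, while the primary allylic acetate, the E trisubstituted olefin and both stereocentres (neither α to a carbonyl) should be unaffected.

**Compound list**

1 | (chloromethyl)dimethyl(phenyl)silane | ClC[Si](C)(C)c1ccccc1 | starting material
2 | 3-methylcyclopent-2-en-1-one | CC1=CC(=O)CC1 | starting material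
3 | [(dimethylphenylsilyl)methyl]magnesium chloride | Cl[Mg]C[Si](C)(C)c1ccccc1 | intermediate
4 | chloromagnesium (R)-3-[(dimethylphenylsilyl)methyl]-3-methylcyclopent-1-en-1-olate | Cl[Mg]OC1=C[C@](C)(C[Si](C)(C)c2ccccc2)CC1 | intermediate
5 | (R)-3-[(dimethylphenylsilyl)methyl]-3-methyl-1-(trimethylsilyloxy)cyclopent-1-ene | C[Si](C)(C)OC1=C[C@](C)(C[Si](C)(C)c2ccccc2)CC1 | intermediate
6 | methyl vinyl ketone (but-3-en-2-one) | CC(=O)C=C | starting material
7 | (2S,3R)-3-[(dimethylphenylsilyl)methyl]-3-methyl-2-(3-oxobutyl)cyclopentan-1-one | CC(=O)CC[C@@H]1C(=O)CC[C@@]1(C)C[Si](C)(C)c2ccccc2 | intermediate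
8 | (2S,3R)-3-[(dimethylphenylsilyl)methyl]-3-methyl-2-[2-(2-methyl-1,3-dioxolan-2-yl)ethyl]cyclopentan-1-one | CC1(CC[C@@H]2C(=O)CC[C@@]2(C)C[Si](C)(C)c3ccccc3)OCCO1 | intermediate
9 | isopropenylmagnesium bromide (prop-1-en-2-ylmagnesium bromide) | C=C(C)[Mg]Br | starting material
10 | (2S,3R)-3-[(dimethylphenylsilyl)methyl]-3-methyl-2-[2-(2-methyl-1,3-dioxolan-2-yl)ethyl]-1-(prop-1-en-2-yl)cyclopentan-1-ol, C1 configuration open | CC1(CC[C@@H]2C(O)(C(C)=C)CC[C@@]2(C)C[Si](C)(C)c3ccccc3)OCCO1 | intermediate
11 | (3R,4R)-4-[(dimethylphenylsilyl)methyl]-2,2,4-trimethyl-3-[2-(2-methyl-1,3-dioxolan-2-yl)ethyl]cyclohexan-1-one | CC1(CC[C@@H]2C(C)(C)C(=O)CC[C@@]2(C)C[Si](C)(C)c3ccccc3)OCCO1 | intermediate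
12 | hydrazone of ketone 11 | CC1(CC[C@@H]2C(C)(C)C(=NN)CC[C@@]2(C)C[Si](C)(C)c3ccccc3)OCCO1 | intermediate
13 | dimethyl(phenyl){[(1R,2R)-1,3,3-trimethyl-2-[2-(2-methyl-1,3-dioxolan-2-yl)ethyl]cyclohexyl]methyl}silane | CC1(CC[C@@H]2C(C)(C)CCC[C@@]2(C)C[Si](C)(C)c3ccccc3)OCCO1 | intermediate
14 | {(1R,2R)-1,3,3-trimethyl-2-[2-(2-methyl-1,3-dioxolan-2-yl)ethyl]cyclohexyl}methanol | CC1(CC[C@@H]2C(C)(C)CCC[C@@]2(C)CO)OCCO1 | intermediate
15 | (1R,2R)-1,3,3-trimethyl-2-[2-(2-methyl-1,3-dioxolan-2-yl)ethyl]cyclohexane-1-carbaldehyde | CC1(CC[C@@H]2C(C)(C)CCC[C@@]2(C)C=O)OCCO1 | intermediate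
16 | 1-{(1R,2R)-1,3,3-trimethyl-2-[2-(2-methyl-1,3-dioxolan-2-yl)ethyl]cyclohexyl}ethan-1-ol, both carbinol epimers | CC1(CC[C@@H]2C(C)(C)CCC[C@@]2(C)C(C)O)OCCO1 | intermediate
17 | 1-{(1R,2R)-1,3,3-trimethyl-2-[2-(2-methyl-1,3-dioxolan-2-yl)ethyl]cyclohexyl}ethan-1-one | CC1(CC[C@@H]2C(C)(C)CCC[C@@]2(C)C(C)=O)OCCO1 | intermediate
18 | prenyl acetate (3-methylbut-2-en-1-yl acetate) | CC(C)=CCOC(C)=O | starting material
19 | (E)-4-hydroxy-3-methylbut-2-en-1-yl acetate | OC/C(C)=C/COC(C)=O | intermediate
20 | (E)-4-bromo-3-methylbut-2-en-1-yl acetate | BrC/C(C)=C/COC(C)=O | intermediate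
21 | lithium enolate of methyl ketone 17 | CC1(CC[C@@H]2C(C)(C)CCC[C@@]2(C)C(=C)O[Li])OCCO1 | intermediate
22 | (2E)-3-methyl-6-oxo-6-{(1R,2R)-1,3,3-trimethyl-2-[2-(2-methyl-1,3-dioxolan-2-yl)ethyl]cyclohexyl}hex-2-en-1-yl acetate | CC1(CC[C@@H]2C(C)(C)CCC[C@@]2(C)C(=O)CC/C(C)=C/COC(C)=O)OCCO1 | intermediate
23 | (2E)-3-methyl-6-oxo-6-[(1R,2R)-1,3,3-trimethyl-2-(3-oxobutyl)cyclohexyl]hex-2-en-1-yl acetate | CC(=O)CC[C@@H]1C(C)(C)CCC[C@@]1(C)C(=O)CC/C(C)=C/COC(C)=O | target

**Step count and risks**

Total steps: 14. Longest linear sequence: 12 (steps 1–10, 13 and 14); steps 11 and 12 make the side-chain bromide separately.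

Step 5 is the most likely to fail. After hydrogen-atom transfer and oxidation, closure of the hydroxyl onto C4 to a spiro-epoxide, or shift of the ring CH2 instead of C5, may outrun the wanted shift, because expansion of a five-membered ring releases little strain. The fallback sets out from 10 and comes back at 11. A bromonium ion formed on the isopropenyl group with NBS (propylene oxide, i-PrOH, 0 °C) triggers the same C5 shift as a halo-semipinacol rearrangement and gives the 2-(bromomethyl) analogue of ketone 11 F1. Its C–Br bond is then reduced with Bu3SnH (excess, concentrated, AIBN, toluene, 80 °C) to give 11.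

Step 1 is the second risk. Facial discrimination by the copper–NHC catalyst may be insufficient for a five-membered enone with the bulky α-silyl Grignard reagent, and uncatalysed 1,2-addition may compete. The fallback sets out from 1 (as its Grignard reagent 3) and comes back at 5, with the roles of the two carbon groups exchanged. Reagent 3 adds to commercial 3-ethoxycyclopent-2-en-1-one to give the 1,2-adduct 3-ethoxy-1-[(dimethylphenylsilyl)methyl]cyclopent-2-en-1-ol F2. Brief treatment with dilute HCl in the work-up (Stork–Danheiser transposition) converts it into 3-[(dimethylphenylsilyl)methyl]cyclopent-2-en-1-one F3. Copper-catalysed asymmetric conjugate addition of Me3Al (Cu(OTf)2, chiral phosphoramidite or NHC ligand, Et2O, −30 °C), a combination with stronger precedent for β-substituted cyclopentenones, gives the dimethylaluminium enolate F4. Silylation of F4 with TMSOTf returns to enol silane 5.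

Step 13 is the third risk. Proton exchange between the product ketone and the enolate may lead to double alkylation, and the enolate may take the acyl group from the allylic acetate. The fallback sets out from 15 and comes back at 22. Lithiated methyl phenyl sulfone (PhSO2CH3, n-BuLi, THF, −78 °C) adds to aldehyde 15 to give the β-hydroxy sulfone F5. Oxidation (n-Pr4N[RuO4], NMO) gives the β-keto sulfone F6. Its stabilised anion (K2CO3, DMF, rt) is alkylated once by bromide 20 to give the alkylated keto sulfone F7. Reductive desulfonylation (SmI2, THF–MeOH, −78 °C) gives 22.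

**Further compounds**

F1 | step 5 | 2-(bromomethyl) analogue of ketone 11, both epimers at the bromomethyl-bearing carbon | CC1(CC[C@@H]2C(C)(CBr)C(=O)CC[C@@]2(C)C[Si](C)(C)c3ccccc3)OCCO1
F2 | step 1 | 3-ethoxy-1-[(dimethylphenylsilyl)methyl]cyclopent-2-en-1-ol | CCOC1=CC(O)(C[Si](C)(C)c2ccccc2)CC1
F3 | step 1 | 3-[(dimethylphenylsilyl)methyl]cyclopent-2-en-1-one | O=C1C=C(C[Si](C)(C)c2ccccc2)CC1
F4 | step 1 | dimethylaluminium (R)-3-[(dimethylphenylsilyl)methyl]-3-methylcyclopent-1-en-1-olate | C[Al](C)OC1=C[C@](C)(C[Si](C)(C)c2ccccc2)CC1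
F5 | step 13 | 2-(phenylsulfonyl)-1-{(1R,2R)-1,3,3-trimethyl-2-[2-(2-methyl-1,3-dioxolan-2-yl)ethyl]cyclohexyl}ethan-1-ol | CC1(CC[C@@H]2C(C)(C)CCC[C@@]2(C)C(O)CS(=O)(=O)c3ccccc3)OCCO1
F6 | step 13 | 2-(phenylsulfonyl)-1-{(1R,2R)-1,3,3-trimethyl-2-[2-(2-methyl-1,3-dioxolan-2-yl)ethyl]cyclohexyl}ethan-1-one | CC1(CC[C@@H]2C(C)(C)CCC[C@@]2(C)C(=O)CS(=O)(=O)c3ccccc3)OCCO1
F7 | step 13 | 5-(phenylsulfonyl) derivative of ketal acetate 22 | CC1(CC[C@@H]2C(C)(C)CCC[C@@]2(C)C(=O)C(C/C(C)=C/COC(C)=O)S(=O)(=O)c3ccccc3)OCCO1
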